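**Retrosynthetic overview**

1. The 4-methoxybenzoate is attached last to diol 19. The whole hydroazulene core comes from monocyclic cyclopentene 16 in one operation that forms C8–C8a and C6=C7 (azulene numbering: C1 ketone, C3 isopropyl, C3a hydroxyl, C6 methyl, C8 ester oxygen, C8a methyl).
2. Enabling feature: the γ,δ-unsaturated ketone C1(=O)–C8a–C8(O)–C7=C6. Quaternary C8a, α to the cyclopentanone carbonyl, carries oxygenated C8, and the γ,δ-olefin is the only double bond of the seven-membered ring. This is a Claisen retron (C8–C8a) whose vinyl product is closed onto an isopropenyl arm by ring-closing metathesis (C6=C7).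
3. 16 comes from vinylogous ester 12 by Grignard 1,2-addition, which sets C3a anti to the isopropyl group. 12 comes from chloro enone 8 and the E-configured silyloxy allyl alcohol 11.
4. The C3 stereocentre comes from an Evans alkylation; alkyne hydration and a Dieckmann-type closure then give cyclopentanedione 7.
5. Ring order: five-membered ring first (step 4), seven-membered ring last (step 10).

Key step: step 10

Assumption: anions made by deprotonation inside a step (enolates, alkoxides, ylides) are treated as reactive forms of the listed compounds and are not numbered, and dione 7 is drawn as its diketo tautomer although it should exist mainly as the enol.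

**Route**

Step 1
Reactants: 1 (4R)-4-benzyl-1,3-oxazolidin-2-one; 2 3-methylbutanoyl chloride
Product: 3 (4R)-4-benzyl-3-(3-methylbutanoyl)-1,3-oxazolidin-2-one
Conditions: Et3N, DMAP (cat.), CH2Cl2, 0 °C to rt
Reagents that add atoms: none
Why: DMAP-catalysed N-acylation of the oxazolidinone by the acid chloride (nucleophilic acyl substitution) should give the Evans imide without forming a stereocentre.

Step 2
Reactants: 3 (4R)-4-benzyl-3-(3-methylbutanoyl)-1,3-oxazolidin-2-one; 4 1-bromobut-2-yne
Product: 5 (4R)-4-benzyl-3-[(2R)-2-(propan-2-yl)hex-4-ynoyl]-1,3-oxazolidin-2-one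
Conditions: NaN(SiMe3)2, THF, −78 °C; then 4, −78 to −20 °C
Reagents that add atoms: none
Why: Evans asymmetric alkylation, in which the chelated Z sodium enolate is alkylated by the propargylic bromide on the face opposite the benzyl group, should set the isopropyl-bearing centre (later C3) as R.

Step 3
Reactants: 5 (4R)-4-benzyl-3-[(2R)-2-(propan-2-yl)hex-4-ynoyl]-1,3-oxazolidin-2-one
Product: 6 (4R)-4-benzyl-3-[(2R)-4-oxo-2-(propan-2-yl)hexanoyl]-1,3-oxazolidin-2-one
Conditions: Ph3PAuCl (2 mol%), AgOTf (2 mol%), 1,4-dioxane/H2O 10:1, 60 °C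
Reagents that add atoms: water, O
Why: Gold-catalysed alkyne hydration with neighbouring-group participation (5-exo-dig attack of the imide carbonyl oxygen on the gold-bound alkyne) should place the new oxygen on C4 of the chain and give only the γ-keto imide, leaving the stereocentre untouched.

Step 4
Reactants: 6 (4R)-4-benzyl-3-[(2R)-4-oxo-2-(propan-2-yl)hexanoyl]-1,3-oxazolidin-2-one
Product: 7 (4R)-2-methyl-4-(propan-2-yl)cyclopentane-1,3-dione
Conditions: LiN(SiMe3)2 (2.2 equiv), THF, −78 to 0 °C; 1 M HCl work-up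
Reagents that add atoms: none
Why: Dieckmann-type (intramolecular Claisen) condensation, in which the ethyl-ketone enolate attacks the imide carbonyl in a 5-exo-trig closure and expels the auxiliary, should end as the stable 1,3-dione enolate, which protects the stereocentre from epimerisation.

Step 5
Reactants: 7 (4R)-2-methyl-4-(propan-2-yl)cyclopentane-1,3-dione
Product: 8 (5R)-3-chloro-2-methyl-5-(propan-2-yl)cyclopent-2-en-1-one
Conditions: (COCl)2, DMF (cat.), CH2Cl2, 0 °C to rt
Reagents that add atoms: oxalyl chloride, O=C(Cl)C(=O)Cl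
Why: Vilsmeier-type activation of the vinylogous acid followed by addition–elimination of chloride should occur at the less hindered enol oxygen, remote from the isopropyl group, so that chlorine ends on C3 and the ketone stays next to the stereocentre.

Step 6
Reactants: 9 malondialdehyde tetrabutylammonium salt
Product: 10 (2E)-3-{[tert-butyl(dimethyl)silyl]oxy}prop-2-enal
Conditions: tBuMe2SiCl, CH2Cl2, 0 °C to rt
Reagents that add atoms: tert-butyl(chloro)dimethylsilane, CC(C)(C)[Si](C)(C)Cl
Why: O-silylation of the W-shaped malondialdehyde enolate should give the E silyl enol ether with retention of the enolate geometry.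

Step 7
Reactants: 10 (2E)-3-{[tert-butyl(dimethyl)silyl]oxy}prop-2-enal
Product: 11 (2E)-3-{[tert-butyl(dimethyl)silyl]oxy}prop-2-en-1-ol
Conditions: iBu2AlH, CH2Cl2, −78 °C; aq. KNaC4H4O6 (potassium sodium tartrate) work-up
Reagents that add atoms: none
Why: 1,2-Reduction of the enal by the aluminium hydride at low temperature should give the allylic alcohol without touching the silyl enol ether or its E geometry.

Step 8
Reactants: 8 (5R)-3-chloro-2-methyl-5-(propan-2-yl)cyclopent-2-en-1-one; 11 (2E)-3-{[tert-butyl(dimethyl)silyl]oxy}prop-2-en-1-ol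
Product: 12 (5R)-3-{[(2E)-3-{[tert-butyl(dimethyl)silyl]oxy}prop-2-en-1-yl]oxy}-2-methyl-5-(propan-2-yl)cyclopent-2-en-1-one
Conditions: NaH, THF, 0 °C; then 8, −40 to 0 °C
Reagents that add atoms: none
Why: Addition–elimination (vinylogous acyl substitution) of the sodium alkoxide of 11 at the chlorine-bearing carbon of 8 should give the vinylogous ester without involving the E enol ether or the α′ stereocentre.

Step 9
Reactants: 12 (5R)-3-{[(2E)-3-{[tert-butyl(dimethyl)silyl]oxy}prop-2-en-1-yl]oxy}-2-methyl-5-(propan-2-yl)cyclopent-2-en-1-one; 13 4-bromo-2-methylbut-1-ene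
Product: 16 triethyl{[(1S,5R)-3-{[(2E)-3-{[tert-butyl(dimethyl)silyl]oxy}prop-2-en-1-yl]oxy}-2-methyl-1-(3-methylbut-3-en-1-yl)-5-(propan-2-yl)cyclopent-2-en-1-yl]oxy}silane, via butenyl Grignard reagent 14 (not isolated), via bromomagnesium alkoxide 15 (not isolated)
Conditions: Mg, THF, rt (13 to 14); then 12, THF, −78 to −30 °C; then Et3SiOTf, −78 to 0 °C; aq. NaHCO3 work-up
Reagents that add atoms: triethylsilyl trifluoromethanesulfonate, CC[Si](CC)(CC)OS(=O)(=O)C(F)(F)F
Why: Grignard 1,2-addition to the vinylogous ester carbonyl (the first stage of a Stork–Danheiser sequence) anti to the adjacent isopropyl group should set C3a with its oxygen cis to isopropyl, and O-silylation of the alkoxide in the same flask avoids isolating the acid-labile tertiary allylic alcohol.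

Step 10
Reactants: 16 triethyl{[(1S,5R)-3-{[(2E)-3-{[tert-butyl(dimethyl)silyl]oxy}prop-2-en-1-yl]oxy}-2-methyl-1-(3-methylbut-3-en-1-yl)-5-(propan-2-yl)cyclopent-2-en-1-yl]oxy}silane
Product: 18 (3R,3aS,8R,8aR)-8-{[tert-butyl(dimethyl)silyl]oxy}-6,8a-dimethyl-3-(propan-2-yl)-3a-[(triethylsilyl)oxy]-3,3a,4,5,8,8a-hexahydroazulen-1(2H)-one, via Claisen ketone 17 (not isolated)
Conditions: PhMe (0.005 M), BHT (cat.), 110 °C; then second-generation Hoveyda–Grubbs catalyst (10 mol%), 80 °C, argon sparge
Reagents that add atoms: none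
Why: Heating 16 should trigger a Claisen [3,3]-sigmatropic rearrangement of the allyl enol ether, in which the bond from the ring oxygen to the allyl CH2 breaks, C8–C8a forms and the C1 ketone and a vinyl group on C8 appear (17); the ruthenium alkylidene then joins this vinyl group to the isopropenyl group by ring-closing metathesis, forming C6=C7 and releasing ethene. The closest known reaction types are the aliphatic Claisen rearrangement of allyl enol ethers of 2-alkylcycloalkanones to α-quaternary ketones, which a donor on the allyl terminus accelerates, and ring-closing metathesis to trisubstituted cycloalkenes. The seven-membered ring is closed by the metathesis step as a ring with a Z trisubstituted olefin, which is possible only when the two alkenyl arms are cis on the cyclopentanone. C8a is set by the face of the enol ether that receives the allyl terminus, expected to be the face anti to the pseudo-axial triethylsilyloxy group on C3a and to the cis isopropyl group, which is the face of the butenyl arm; C8 is set relative to C8a by the chair transition state, in which the E enol ether places the silyloxy group equatorial. The step needs this facial selectivity and the E geometry of the silyl enol ether, which the bulky tertiary silyl ether and the E-configured alcohol 11 are meant to secure; there is no regiochemical choice, because 16 has one allyl vinyl ether array and 17 has only two terminal alkenes.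

Step 11
Reactants: 18 (3R,3aS,8R,8aR)-8-{[tert-butyl(dimethyl)silyl]oxy}-6,8a-dimethyl-3-(propan-2-yl)-3a-[(triethylsilyl)oxy]-3,3a,4,5,8,8a-hexahydroazulen-1(2H)-one
Product: 19 (3R,3aS,8R,8aR)-3a,8-dihydroxy-6,8a-dimethyl-3-(propan-2-yl)-3,3a,4,5,8,8a-hexahydroazulen-1(2H)-one
Conditions: HF·pyridine, pyridine, THF, 0 to 40 °C
Reagents that add atoms: none
Why: Fluoride-mediated desilylation of both silyl ethers under buffered, non-basic conditions should spare the β-hydroxy ketone from retro-aldol cleavage and leave all stereocentres untouched.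

Step 12
Reactants: 19 (3R,3aS,8R,8aR)-3a,8-dihydroxy-6,8a-dimethyl-3-(propan-2-yl)-3,3a,4,5,8,8a-hexahydroazulen-1(2H)-one; 20 4-methoxybenzoyl chloride
Product: 21 (3R,3aS,8R,8aR)-3a-hydroxy-6,8a-dimethyl-1-oxo-3-(propan-2-yl)-1,2,3,3a,4,5,8,8a-octahydroazulen-8-yl 4-methoxybenzoate
Conditions: Et3N, DMAP, CH2Cl2, 0 °C to rt
Reagents that add atoms: none
Why: DMAP-catalysed esterification with the acid chloride should be selective for the secondary allylic C8 hydroxyl, because the tertiary C3a hydroxyl is too hindered to be acylated, and it touches no stereocentre.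

**Compound list**

1 | (4R)-4-benzyl-1,3-oxazolidin-2-one | O=C1OC[C@@H](Cc2ccccc2)N1 | starting material
2 | 3-methylbutanoyl chloride | CC(C)CC(=O)Cl | starting material
3 | (4R)-4-benzyl-3-(3-methylbutanoyl)-1,3-oxazolidin-2-one | O=C1OC[C@@H](Cc2ccccc2)N1C(=O)CC(C)C | intermediate
4 | 1-bromobut-2-yne | CC#CCBr | starting material
5 | (4R)-4-benzyl-3-[(2R)-2-(propan-2-yl)hex-4-ynoyl]-1,3-oxazolidin-2-one | O=C1OC[C@@H](Cc2ccccc2)N1C(=O)[C@@H](C(C)C)CC#CC | intermediate
6 | (4R)-4-benzyl-3-[(2R)-4-oxo-2-(propan-2-yl)hexanoyl]-1,3-oxazolidin-2-one | O=C1OC[C@@H](Cc2ccccc2)N1C(=O)[C@@H](C(C)C)CC(=O)CC | intermediate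
7 | (4R)-2-methyl-4-(propan-2-yl)cyclopentane-1,3-dione | CC1C(=O)C[C@H](C(C)C)C1=O | intermediate
8 | (5R)-3-chloro-2-methyl-5-(propan-2-yl)cyclopent-2-en-1-one | CC1=C(Cl)C[C@H](C(C)C)C1=O | intermediate
9 | malondialdehyde tetrabutylammonium salt | [O-]/C=C/C=O.CCCC[N+](CCCC)(CCCC)CCCC | starting material
10 | (2E)-3-{[tert-butyl(dimethyl)silyl]oxy}prop-2-enal | O=C/C=C/O[Si](C)(C)C(C)(C)C | intermediate
11 | (2E)-3-{[tert-butyl(dimethyl)silyl]oxy}prop-2-en-1-ol | OC/C=C/O[Si](C)(C)C(C)(C)C | intermediate
12 | (5R)-3-{[(2E)-3-{[tert-butyl(dimethyl)silyl]oxy}prop-2-en-1-yl]oxy}-2-methyl-5-(propan-2-yl)cyclopent-2-en-1-one | CC1=C(OC/C=C/O[Si](C)(C)C(C)(C)C)C[C@H](C(C)C)C1=O | intermediate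
13 | 4-bromo-2-methylbut-1-ene | C=C(C)CCBr | starting material
14 | (3-methylbut-3-en-1-yl)magnesium bromide | C=C(C)CC[Mg]Br | intermediate
15 | bromomagnesium (1S,5R)-3-{[(2E)-3-{[tert-butyl(dimethyl)silyl]oxy}prop-2-en-1-yl]oxy}-2-methyl-1-(3-methylbut-3-en-1-yl)-5-(propan-2-yl)cyclopent-2-en-1-olate | C=C(C)CC[C@]1(O[Mg]Br)[C@@H](C(C)C)CC(OC/C=C/O[Si](C)(C)C(C)(C)C)=C1C | intermediate
16 | triethyl{[(1S,5R)-3-{[(2E)-3-{[tert-butyl(dimethyl)silyl]oxy}prop-2-en-1-yl]oxy}-2-methyl-1-(3-methylbut-3-en-1-yl)-5-(propan-2-yl)cyclopent-2-en-1-yl]oxy}silane (silyloxy group cis to isopropyl) | C=C(C)CC[C@]1(O[Si](CC)(CC)CC)[C@@H](C(C)C)CC(OC/C=C/O[Si](C)(C)C(C)(C)C)=C1C | intermediate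
17 | (2R,3S,4R)-2-[(1R)-1-{[tert-butyl(dimethyl)silyl]oxy}prop-2-en-1-yl]-2-methyl-3-(3-methylbut-3-en-1-yl)-4-(propan-2-yl)-3-[(triethylsilyl)oxy]cyclopentan-1-one | C=C(C)CC[C@]1(O[Si](CC)(CC)CC)[C@@H](C(C)C)CC(=O)[C@]1(C)[C@H](O[Si](C)(C)C(C)(C)C)C=C | intermediate
18 | (3R,3aS,8R,8aR)-8-{[tert-butyl(dimethyl)silyl]oxy}-6,8a-dimethyl-3-(propan-2-yl)-3a-[(triethylsilyl)oxy]-3,3a,4,5,8,8a-hexahydroazulen-1(2H)-one | CC(C)(C)[Si](C)(C)O[C@@H]1C=C(C)CC[C@]2(O[Si](CC)(CC)CC)[C@@H](C(C)C)CC(=O)[C@]12C | intermediate
19 | (3R,3aS,8R,8aR)-3a,8-dihydroxy-6,8a-dimethyl-3-(propan-2-yl)-3,3a,4,5,8,8a-hexahydroazulen-1(2H)-one | O[C@@H]1C=C(C)CC[C@]2(O)[C@@H](C(C)C)CC(=O)[C@]12C | intermediate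
20 | 4-methoxybenzoyl chloride | COc1ccc(C(=O)Cl)cc1 | starting material
21 | (3R,3aS,8R,8aR)-3a-hydroxy-6,8a-dimethyl-1-oxo-3-(propan-2-yl)-1,2,3,3a,4,5,8,8a-octahydroazulen-8-yl 4-methoxybenzoate | COc1ccc(C(=O)O[C@@H]2C=C(C)CC[C@]3(O)[C@@H](C(C)C)CC(=O)[C@]23C)cc1 | target

**Step count and risks**

Total step count: 12. Longest linear sequence: 10 steps (1, 2, 3, 4, 5, 8, 9, 10, 11, 12); steps 6 and 7 make the side-chain alcohol 11.

Step 10. Process at risk: poor facial selectivity in the sigmatropic step (delivery of the allyl terminus to the face of the silyloxy group) would give the C8a epimer, whose two alkenyl arms are trans and cannot close to the cis-fused ring.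

Step 9. Process at risk: deprotonation of the hindered, enolisable ketone by the basic Grignard reagent instead of addition, with erosion of the neighbouring stereocentre. Fallback, from 12 back to 16: the butenyl arm is assembled from two smaller nucleophiles.
- Corey–Chaykovsky epoxidation of 12 (Me3SI, KN(SiMe3)2, THF, −10 °C; methylene transfer anti to the isopropyl group) should give the spiro-epoxide (3S,7R)-5-{[(2E)-3-{[tert-butyl(dimethyl)silyl]oxy}prop-2-en-1-yl]oxy}-4-methyl-7-(propan-2-yl)-1-oxaspiro[2.4]hept-4-ene F1.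
- Copper-catalysed opening at the epoxide CH2 with commercial 2-methylallylmagnesium chloride (CuI cat., THF, −40 °C) gives chloromagnesium (1S,5R)-3-{[(2E)-3-{[tert-butyl(dimethyl)silyl]oxy}prop-2-en-1-yl]oxy}-2-methyl-1-(3-methylbut-3-en-1-yl)-5-(propan-2-yl)cyclopent-2-en-1-olate F2.
- F2 is silylated in the same flask with Et3SiOTf to give 16.

Step 8. Process at risk: the sodium alkoxide of 11 is basic enough to epimerise the α′ stereocentre of 8 or to degrade the silyl enol ether before substitution is complete. Fallback, from 7 (with 11) back to 12, no new compound: neutral Mitsunobu O-alkylation of the vinylogous acid 7 with 11 (PPh3, diisopropyl azodicarboxylate, THF, 0 °C). This bypasses 8 and should form the same enol ether at the less hindered enol oxygen.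

Further compounds
F1 | step 9 | (3S,7R)-5-{[(2E)-3-{[tert-butyl(dimethyl)silyl]oxy}prop-2-en-1-yl]oxy}-4-methyl-7-(propan-2-yl)-1-oxaspiro[2.4]hept-4-ene | C1O[C@]12[C@@H](C(C)C)CC(OC/C=C/O[Si](C)(C)C(C)(C)C)=C2C
F2 | step 9 | chloromagnesium (1S,5R)-3-{[(2E)-3-{[tert-butyl(dimethyl)silyl]oxy}prop-2-en-1-yl]oxy}-2-methyl-1-(3-methylbut-3-en-1-yl)-5-(propan-2-yl)cyclopent-2-en-1-olate | C=C(C)CC[C@]1(O[Mg]Cl)[C@@H](C(C)C)CC(OC/C=C/O[Si](C)(C)C(C)(C)C)=C1C
F0 | step 8 | none | none
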